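Ring A of this labdane is a bare cyclohexane whose C2–C3 bond joins C1 (on quaternary C10) to C3 (on gem-dimethyl C4). The route completes ring B first and closes ring A last across C2–C3 by ring-closing metathesis with hydrogenation on the same ruthenium, exploiting that both alkene arms sit on fully substituted carbons held trans-diequatorial on ring B. The precursor is a cyclohexanone in which C10 carries methyl and allyl, C5 a 1,1-dimethylallyl group trans to the allyl, and C9 a 3-oxobutyl arm beside the C8 ketone. One operation gives the saturated trans-decalin; the 8α-carbinol and (E)-allylic acetate follow.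

Key step: step 7

Remark: labdane numbering (C1–C20) is used for positions in all intermediates; the target is taken as the normal-series labdane (5S,8R,9R,10S,13E) that its SMILES defines.

Step 1
Reactants: 1 methyl 3,3-dimethylpent-4-enoate
Product: 2 3,3-dimethylpent-4-enal
Conditions: i-Bu2AlH (1.05 equiv), CH2Cl2, −78 °C; Rochelle-salt work-up
Reagents that add atoms: none
Why: Half-reduction of an ester with i-Bu2AlH at −78 °C stops at the aluminium hemiacetal, which releases the aldehyde only on work-up, and the isolated alkene is inert.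

Step 2
Reactants: 2 3,3-dimethylpent-4-enal; 3 but-3-en-2-one
Product: 5 (4R)-4-(2-methylbut-3-en-2-yl)cyclohex-2-en-1-one, via keto aldehyde 4 (not isolated)
Conditions: (S)-2-(methoxydiphenylmethyl)pyrrolidine (5 mol %), ethyl 3,4-dihydroxybenzoate (20 mol %), neat, 4 °C; then LiOH (20 mol %), i-PrOH, rt
Reagents that add atoms: but-3-en-2-one (3), CC(=O)C=C
Why: Enamine-catalysed asymmetric Michael addition followed by intramolecular aldol condensation (organocatalytic Robinson annulation) should work because the (S)-pyrrolidine forms the E-enamine of 2 and shields one face with its diphenylmethyl group, so the enone adds to the open face and sets C5 (S in 4, R in 5).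

Step 3
Reactants: 5 (4R)-4-(2-methylbut-3-en-2-yl)cyclohex-2-en-1-one; 6 methylmagnesium bromide; 7 chlorotrimethylsilane
Product: 8 trimethyl{[(3S,4R)-3-methyl-4-(2-methylbut-3-en-2-yl)cyclohex-1-en-1-yl]oxy}silane
Conditions: MeMgBr, CuBr·SMe2 (10 mol %), TMSCl, DMPU, THF, −78 °C; Et3N, cold NaHCO3 work-up
Reagents that add atoms: methylmagnesium bromide (6), C[Mg]Br; chlorotrimethylsilane (7), C[Si](C)(C)Cl
Why: Copper-catalysed conjugate addition of a Grignard reagent with chlorosilane trapping gives the regiodefined enol silane, and the new methyl-bearing centre (expected trans to the C5 group) is erased in step 4, so its configuration is immaterial.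

Step 4
Reactants: 8 trimethyl{[(3S,4R)-3-methyl-4-(2-methylbut-3-en-2-yl)cyclohex-1-en-1-yl]oxy}silane
Product: 9 (4R)-3-methyl-4-(2-methylbut-3-en-2-yl)cyclohex-2-en-1-one
Conditions: Pd(OAc)2 (10 mol %), O2 (1 atm), DMSO, rt
Reagents that add atoms: none
Why: Saegusa–Ito oxidation proceeds through a palladium enolate at C9 and β-hydride elimination of the only β-hydrogen (on C10), which should restore the enone with the β-methyl group in place and leave C5 and the vinyl group (no allylic hydrogen) untouched.

Step 5
Reactants: 9 (4R)-3-methyl-4-(2-methylbut-3-en-2-yl)cyclohex-2-en-1-one; 10 allylmagnesium bromide; 7 chlorotrimethylsilane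
Product: 11 trimethyl{[(3S,4S)-3-methyl-4-(2-methylbut-3-en-2-yl)-3-(prop-2-en-1-yl)cyclohex-1-en-1-yl]oxy}silane
Conditions: allylMgBr, CuBr·SMe2 (1.1 equiv), TMSCl, THF, −78 °C; Et3N, cold NaHCO3 work-up
Reagents that add atoms: allylmagnesium bromide (10), C=CC[Mg]Br; chlorotrimethylsilane (7), C[Si](C)(C)Cl
Why: Chlorosilane-accelerated conjugate addition of allylcopper should set C10 because A(1,2) strain with the C10 methyl forces the bulky C5 group pseudoaxial, so allyl adds to the opposite face (allyl trans to the 1,1-dimethylallyl group, methyl cis) and the enolate is kept as the C8–C9 enol silane.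

Step 6
Reactants: 11 trimethyl{[(3S,4S)-3-methyl-4-(2-methylbut-3-en-2-yl)-3-(prop-2-en-1-yl)cyclohex-1-en-1-yl]oxy}silane; 3 but-3-en-2-one
Product: 12 (3S,4S)-3-methyl-4-(2-methylbut-3-en-2-yl)-2-(3-oxobutyl)-3-(prop-2-en-1-yl)cyclohexan-1-one (C2 epimers)
Conditions: TiCl4 (1.0 equiv), CH2Cl2, −78 °C; aq. NaHCO3
Reagents that add atoms: but-3-en-2-one (3), CC(=O)C=C
Why: Mukaiyama–Michael addition delivers the 3-oxobutyl arm only at C9, because the TiCl4-activated enone is attacked by the preformed enol silane without enolate equilibration; C9 forms as a mixture that is corrected in step 8.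

Step 7
Reactants: 12 (3S,4S)-3-methyl-4-(2-methylbut-3-en-2-yl)-2-(3-oxobutyl)-3-(prop-2-en-1-yl)cyclohexan-1-one (C2 epimers)
Product: 14 (4aS,8aS)-5,5,8a-trimethyl-1-(3-oxobutyl)octahydronaphthalen-2(1H)-one as C1 epimers, via cyclohexene 13 (not isolated)
Conditions: second-generation Grubbs catalyst RuCl2(=CHPh)(PCy3)(H2IMes) (5 mol %), ClCH2CH2Cl, 50 °C; then H2 (7 bar), 70 °C
Reagents that add atoms: none
Why: The ruthenium alkylidene initiates at the unhindered allyl group on C10, the new alkylidene engages the neopentylic vinyl group on C4 through a metallacyclobutane and ethene is lost to form C2=C3; under H2 the carbene becomes a ruthenium hydride that saturates this cis-disubstituted alkene. The closest known reaction type is tandem ring-closing metathesis–olefin hydrogenation with Grubbs-type catalysts. Ring A closes in a six-membered ring-closing metathesis mode between two monosubstituted terminal alkenes, and the diene offers no other ring size. No stereocentre is created; the trans ring fusion follows from the trans-diequatorial arms fixed in steps 2 and 5, and the quaternary C4 and C10 favour closure (gem-dialkyl effect). The step needs chemoselective reduction of C2=C3 over the two ketones, which is secured because no base or diamine is present to turn the ruthenium hydride towards carbonyl reduction.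

Step 8
Reactants: 14 (4aS,8aS)-5,5,8a-trimethyl-1-(3-oxobutyl)octahydronaphthalen-2(1H)-one (C1 epimers); 15 triethyl phosphonoacetate
Product: 17 ethyl (2E)-3-methyl-5-[(1R,4aS,8aS)-5,5,8a-trimethyl-2-oxodecahydronaphthalen-1-yl]pent-2-enoate, via epimeric keto enoate 16 (not isolated)
Conditions: NaH (1.0 equiv, phosphonate anion preformed), THF, 0 to 40 °C; then NaOEt (20 mol %), EtOH, rt
Reagents that add atoms: triethyl phosphonoacetate (15), CCOC(=O)CP(=O)(OCC)OCC
Why: Horner–Wadsworth–Emmons olefination should occur only at the unhindered methyl ketone (the C8 ketone is flanked by C9 and quaternary C10) and favour the E-enoate, after which ethoxide equilibrates C9 through the C8 enolate to the equatorial 9β side chain, also the product of axial protonation anti to the C10 methyl; the minor Z isomer is to be removed by chromatography.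

Step 9
Reactants: 17 ethyl (2E)-3-methyl-5-[(1R,4aS,8aS)-5,5,8a-trimethyl-2-oxodecahydronaphthalen-1-yl]pent-2-enoate; 18 dibromomethane
Product: 19 ethyl (2E)-3-methyl-5-[(1S,4aS,8aS)-5,5,8a-trimethyl-2-methylidenedecahydronaphthalen-1-yl]pent-2-enoate
Conditions: Zn, CH2Br2, TiCl4, THF, 0 °C (reagent aged); then 17, CH2Cl2, rt
Reagents that add atoms: dibromomethane (18), BrCBr
Why: Takai–Lombardo methylenation converts hindered, enolisable ketones into methylene compounds under non-basic conditions, so C9 should not epimerise and the ester should stay untouched.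

Step 10
Reactants: 19 ethyl (2E)-3-methyl-5-[(1S,4aS,8aS)-5,5,8a-trimethyl-2-methylidenedecahydronaphthalen-1-yl]pent-2-enoate; 20 3-chloroperoxybenzoic acid
Product: 21 ethyl (13E)-8α,17-epoxylabd-13-en-15-oate
Conditions: mCPBA, NaHCO3, CH2Cl2, 0 °C
Reagents that add atoms: 3-chloroperoxybenzoic acid (20), OOC(=O)c1cccc(Cl)c1
Why: Prilezhaev epoxidation is selective for the electron-rich 1,1-disubstituted alkene over the enoate, and the peracid should approach C8 from the α face because the axial β trajectory is blocked by the syn-axial C10 methyl, which places oxygen α and C17 β.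

Step 11
Reactants: 21 ethyl (13E)-8α,17-epoxylabd-13-en-15-oate
Product: 22 (1R,2R,4aS,8aS)-1-[(3E)-5-hydroxy-3-methylpent-3-en-1-yl]-2,5,5,8a-tetramethyldecahydronaphthalen-2-ol
Conditions: LiAlH4, THF, 0 to 50 °C; Rochelle-salt work-up
Reagents that add atoms: none
Why: Hydride opens the spiro-epoxide at its primary carbon (SN2), turning C17 into the axial methyl and leaving the 8α-hydroxyl with C8 unchanged, and reduces the enoate 1,2 to the allylic alcohol.

Step 12
Reactants: 22 (1R,2R,4aS,8aS)-1-[(3E)-5-hydroxy-3-methylpent-3-en-1-yl]-2,5,5,8a-tetramethyldecahydronaphthalen-2-ol; 23 acetic anhydride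
Product: 24 (2E)-5-[(1R,2R,4aS,8aS)-2-hydroxy-2,5,5,8a-tetramethyldecahydronaphthalen-1-yl]-3-methylpent-2-en-1-yl acetate
Conditions: Ac2O (1.1 equiv), pyridine, CH2Cl2, 0 °C
Reagents that add atoms: acetic anhydride (23), CC(=O)OC(C)=O
Why: Acylation should discriminate the primary allylic alcohol from the hindered tertiary C8 alcohol, which is inert to Ac2O/pyridine at 0 °C.

Compound list
1 | methyl 3,3-dimethylpent-4-enoate | COC(=O)CC(C)(C)C=C | starting material
2 | 3,3-dimethylpent-4-enal | O=CCC(C)(C)C=C | intermediate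
3 | but-3-en-2-one (methyl vinyl ketone) | CC(=O)C=C | starting material
4 | (2S)-2-(2-methylbut-3-en-2-yl)-5-oxohexanal | C=CC(C)(C)[C@@H](C=O)CCC(C)=O | intermediate (not isolated)
5 | (4R)-4-(2-methylbut-3-en-2-yl)cyclohex-2-en-1-one | C=CC(C)(C)[C@H]1C=CC(=O)CC1 | intermediate
6 | methylmagnesium bromide | C[Mg]Br | starting material
7 | chlorotrimethylsilane | C[Si](C)(C)Cl | starting material
8 | trimethyl{[(3S,4R)-3-methyl-4-(2-methylbut-3-en-2-yl)cyclohex-1-en-1-yl]oxy}silane | C=CC(C)(C)[C@H]1[C@H](C)C=C(O[Si](C)(C)C)CC1 | intermediate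
9 | (4R)-3-methyl-4-(2-methylbut-3-en-2-yl)cyclohex-2-en-1-one | C=CC(C)(C)[C@H]1C(C)=CC(=O)CC1 | intermediate
10 | allylmagnesium bromide | C=CC[Mg]Br | starting material
11 | trimethyl{[(3S,4S)-3-methyl-4-(2-methylbut-3-en-2-yl)-3-(prop-2-en-1-yl)cyclohex-1-en-1-yl]oxy}silane | C=CC(C)(C)[C@H]1[C@](C)(CC=C)C=C(O[Si](C)(C)C)CC1 | intermediate
12 | (3S,4S)-3-methyl-4-(2-methylbut-3-en-2-yl)-2-(3-oxobutyl)-3-(prop-2-en-1-yl)cyclohexan-1-one, C2 epimers | CC(=O)CCC1[C@@](C)(CC=C)[C@H](C(C)(C)C=C)CCC1=O | intermediate
13 | (4aS,8aS)-5,5,8a-trimethyl-1-(3-oxobutyl)-3,4,4a,5,8,8a-hexahydronaphthalen-2(1H)-one, C1 epimers | CC(=O)CCC1[C@@]2(C)CC=CC(C)(C)[C@@H]2CCC1=O | intermediate (not isolated)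
14 | (4aS,8aS)-5,5,8a-trimethyl-1-(3-oxobutyl)octahydronaphthalen-2(1H)-one, C1 epimers | CC(=O)CCC1[C@@]2(C)CCCC(C)(C)[C@@H]2CCC1=O | intermediate
15 | triethyl phosphonoacetate | CCOC(=O)CP(=O)(OCC)OCC | starting material
16 | ethyl (2E)-3-methyl-5-[(4aS,8aS)-5,5,8a-trimethyl-2-oxodecahydronaphthalen-1-yl]pent-2-enoate, C1 epimers | CCOC(=O)/C=C(\C)CCC1[C@@]2(C)CCCC(C)(C)[C@@H]2CCC1=O | intermediate (not isolated)
17 | ethyl (2E)-3-methyl-5-[(1R,4aS,8aS)-5,5,8a-trimethyl-2-oxodecahydronaphthalen-1-yl]pent-2-enoate | CCOC(=O)/C=C(\C)CC[C@@H]1[C@@]2(C)CCCC(C)(C)[C@@H]2CCC1=O | intermediate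
18 | dibromomethane | BrCBr | starting material
19 | ethyl (2E)-3-methyl-5-[(1S,4aS,8aS)-5,5,8a-trimethyl-2-methylidenedecahydronaphthalen-1-yl]pent-2-enoate (ethyl labda-8(17),13E-dien-15-oate) | CCOC(=O)/C=C(\C)CC[C@@H]1[C@@]2(C)CCCC(C)(C)[C@@H]2CCC1=C | intermediate
20 | 3-chloroperoxybenzoic acid | OOC(=O)c1cccc(Cl)c1 | starting material
21 | ethyl (13E)-8α,17-epoxylabd-13-en-15-oate (spiro-oxirane at C8, oxygen on the α face, CH2 on the β face) | CCOC(=O)/C=C(\C)CC[C@@H]1[C@@]2(C)CCCC(C)(C)[C@@H]2CC[C@@]13OC3 | intermediate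
22 | (1R,2R,4aS,8aS)-1-[(3E)-5-hydroxy-3-methylpent-3-en-1-yl]-2,5,5,8a-tetramethyldecahydronaphthalen-2-ol ((13E)-labd-13-ene-8α,15-diol) | OC/C=C(\C)CC[C@@H]1[C@@]2(C)CCCC(C)(C)[C@@H]2CC[C@@]1(C)O | intermediate
23 | acetic anhydride | CC(=O)OC(C)=O | starting material
24 | (2E)-5-[(1R,2R,4aS,8aS)-2-hydroxy-2,5,5,8a-tetramethyldecahydronaphthalen-1-yl]-3-methylpent-2-en-1-yl acetate (CNP0268033.1) | CC(=O)OC/C=C(\C)CC[C@@H]1[C@@]2(C)CCCC(C)(C)[C@@H]2CC[C@@]1(C)O | target

Total step count: 12. Longest linear sequence: 12 steps (1 to 24).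

Steps most likely to fail

Step 5. The allyl-metal may add 1,2 to the carbonyl of the congested β,β-disubstituted enone, or facial control at C10 may be incomplete. Fallback: from 9, a Hosomi–Sakurai conjugate allylation would replace the organocopper addition (allyltrimethylsilane, Tf2NH 5 mol %, which forms Me3SiNTf2 in situ, CH2Cl2, −78 °C). The allylsilane cannot attack the carbonyl carbon under these conditions, and its silyl group ends on the enolate oxygen, so the reaction should deliver enol silane 11 directly and rejoin the route at 11. It makes no compound outside the list (F0).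

Step 6. Carbon–carbon bond formation at the neopentylic C9 may be too slow, letting the Lewis acid trigger cation–olefin side reactions of the two terminal alkenes or simple hydrolysis of the enol silane. Fallback: from 11, the lithium enolate would be released with MeLi (THF, 0 °C) and added at −78 °C to 3-(trimethylsilyl)but-3-en-2-one, whose silyl group stabilises the developing carbanion and suppresses polymerisation. This should give (3S,4S)-3-methyl-4-(2-methylbut-3-en-2-yl)-2-[3-oxo-2-(trimethylsilyl)butyl]-3-(prop-2-en-1-yl)cyclohexan-1-one F1. Protodesilylation with KF in aqueous MeOH at 0 °C would return to the route at 12.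

Step 10. Facial selectivity of peracid attack on the exocyclic methylene may be poor, so that oxygen is also delivered to the β face and the C8 epimer is carried forward. Fallback: from 19, Markovnikov hydration by oxymercuration–demercuration would be used (Hg(OAc)2, THF–H2O, rt; then NaBH4, aq. NaOH, 0 °C). Water should open the mercurinium ion at C8 along the equatorial α trajectory, away from the syn-axial C10 methyl, to give ethyl (13E)-8α-hydroxylabd-13-en-15-oate F2. Reduction of its ester with i-Bu2AlH (CH2Cl2, −78 °C) would rejoin the route at 22.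

Further compounds
F0 | step 5 | none | none
F1 | step 6 | (3S,4S)-3-methyl-4-(2-methylbut-3-en-2-yl)-2-[3-oxo-2-(trimethylsilyl)butyl]-3-(prop-2-en-1-yl)cyclohexan-1-one | CC(=O)C(CC1[C@@](C)(CC=C)[C@H](C(C)(C)C=C)CCC1=O)[Si](C)(C)C
F2 | step 10 | ethyl (13E)-8α-hydroxylabd-13-en-15-oate | CCOC(=O)/C=C(\C)CC[C@@H]1[C@@]2(C)CCCC(C)(C)[C@@H]2CC[C@@]1(C)O
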